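The vessel is closed, and substrate leaves it through the intermediate, which the nucleophiles then capture. The ledger below follows the substrate, in fractions of its charge.

| flask | substrate | first nucleophile | second nucleophile | remark | time |
|---|---|---|---|---|---|
| teal | 0.050 M | 1 equiv | 0.23 equiv | run made earlier |  |
| green | 0.050 M | 1 equiv | 1.2 equiv | run made earlier |  |
| blue | 0.050 M | 0.53 equiv | 1.8 equiv | run made earlier |  |
| oak | 0.050 M | 0.250 equiv | 0.450 equiv |  | 4.0 d |
| alder | 0.10 M | 0.670 equiv | 0.450 equiv |  | 4.0 d |
| ash | 0.050 M | 1.00 equiv | 1.80 equiv |  | 4.0 d |
| larch | 0.20 M | 0.670 equiv | 0.590 equiv |  | 4.0 d |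
| maple | 0.015 M | 1.00 equiv | 0.590 equiv |  | 4.0 d |

| run | time / h | target / % | substrate / % |
|---|---|---|---|
| teal | 4.00 | 2 | 96 |
| teal | 6.00 | 4 | 92 |
| teal | 10.0 | 7 | 84 |
| teal | 20.0 | 18 | 73 |
| teal | 30.0 | 23 | 63 |
| teal | 50.0 | 34 | 41 |
| green | 4.00 | 2 | 95 |
| green | 6.00 | 1 | 90 |
| green | 10.0 | 8 | 85 |
| green | 20.0 | 12 | 72 |
| green | 30.0 | 15 | 60 |
| green | 50.0 | 23 | 44 |
| blue | 4.00 | 0 | 95 |
| blue | 8.00 | 3 | 87 |
| blue | 15.0 | 6 | 76 |
| blue | 25.0 | 8 | 66 |
| blue | 50.0 | 10 | 42 |

(standard deviation of a reading: 1.5 percentage points)

- percent here means substrate units held: one side product counts as two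
- the numbers in the tables scatter by 1.5 percentage points (one standard deviation)
- candidate steps: substrate -> intermediate; first nucleophile + intermediate -> target; second nucleophile + intermediate -> other capture product; target <-> isomer of the product; substrate + intermediate -> side product

1. the flasks by amount of target, in percent of the substrate charged, highest first, at 4.0 d (oak / alder / ash / larch / maple)
2. the amount of target, in percent of the substrate charged of the flask you put first, at 4.0 d
3. the amount of target, in percent of the substrate charged of the flask you put last, at 4.0 d

1. **Consumed.** At 50.0 h, substrate left reads 41 % in teal, 44 % in green and 42 % in blue, although the nucleophile loadings differ. The step to the intermediate is therefore taken as the rate-limiting step. The mean first-order constant is 0.0172 h⁻¹. This reckoning then books 80.8 % consumed by 4.0 d in each flask.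

2. **Share.** Define the loss number as substrate consumed per unit of target standing. At 50.0 h it reads 1.74 in teal and 2.43 in green. Those flasks differ in second nucleophile per first nucleophile. Each unit of that ratio adds 0.721 to the loss number.

3. **Correction.** Teal's loss number read 1.50 at 20.0 h, so it drifts by 0.00784 h⁻¹. This drift is booked as target leaking to its isomer. Carried to 4.0 d, with the second nucleophile term removed, the base is 1.93. The same drift leaves 64.1 % of the target made still standing.

4. **Closing the books.** Maple's loss number, substrate consumed per unit of target standing at 4.0 d, is 2.36. Maple therefore books 34.3 %. The same entry gives alder 33.5 %, larch 31.5 % and ash 25.0 %.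

5. **Oak.** Oak has ash's ratio, but standing at 25.0 % would need 39.0 % of target made, more than its charge of 0.250 equiv first nucleophile. The charge caps the entry, and the kept fraction leaves 16.0 %.

This reckoning puts maple highest and oak lowest.

The forecast gave maple > alder > larch > ash > oak, with 35 % first (range 29 % to 42 %) and 16 % last (range 12 % to 20 %), and held that “All captures are bimolecular, so partition depends on equivalents, not absolute concentration.”

The flasks give maple > alder > larch > ash > oak, with 34.1 % in maple and 15.1 % in oak.

    substrate → intermediate (k = 2.70 × 10⁻⁴ min⁻¹)
    first nucleophile + intermediate → target (k = 0.0920 L mol⁻¹ min⁻¹)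
    second nucleophile + intermediate → other capture product (k = 0.0540 L mol⁻¹ min⁻¹)
    target ⇌ isomer of the product (K = 0.930, k = 1.90 × 10⁻⁴ min⁻¹)
    substrate + intermediate → side product (k = 0.00380 L mol⁻¹ min⁻¹)

The step from substrate and intermediate to side product, absent from the ledger, makes no difference to oak's target. A neighbour flask repeats maple at 0.0037 M of substrate, with the same equivalents and time. Its ratio of nucleophiles is unchanged, so the loss number 2.36 books 34.3 % of target again. That flask holds 26.8 % of target with 20.7 % of substrate left, so its books read a loss number of 2.96. Its intermediate stands at 25.6 %, more than the 6.50 % in maple.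

All runs were generated by integration for an exercise, noise included.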